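**Retrosynthetic overview**
1. The target is traced back to an α-alkylidene-γ-butyrolactone (exocyclic C12=C13 shifted into the ring last), made from a C12 aldehyde and a lactone phosphorane, and so to a 12,17-diol 19-acid.
2. The diol acid comes from reductive methylation of a C4=C5 unsaturated 19-acid (sets H-5 α and the C4 quaternary centre) after reduction of a temporary δ-lactone that ties C17 (carbonyl) to O–C12 and lets C8 be equilibrated.
3. Key disconnection, both bonds in one operation: C9–C10 and C5–C6 of ring B, between a ring A 1,3-dioxin-4-one (C10 γ-donor, C5 β-acceptor; menthone acetal as traceless chiral activating and leaving group) and 3-ethenyl-5,6-dihydropyran-2-one (C9 β-acceptor, C6 vinylogous donor).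
4. Enabling feature: in ring B (C5–C6–C7–C8–C9–C10) the two bond-receiving carbons C5 and C9 are each β to a carboxyl-level carbon (C19 on C4 of ring A, C17 on C8), so at the enoate level C5 and C9 are acceptors and C10 and C6 the matching γ-donors.
5. Ring order: ring A (bought) → dioxinone ring (auxiliary) → ring B together with the temporary δ-lactone (key step) → lactone opened → butenolide ring.

Key step: step 5

Assumption (remark on the chemistry): labdane numbering is used throughout (ring A = C1–C5, C10; ring B = C5–C10; C17 on C8; C18 methyl and C19 carboxyl on C4; C20 methyl on C10; C11–C16 side chain and lactone), with α/β as in the usual drawing (C20 β). tert-Butyl 2-oxocyclohexane-1-carboxylate, menthone, 5,6-dihydro-2H-pyran-2-one, tributyl(ethenyl)stannane and 3-(triphenylphosphoranylidene)oxolan-2-one are taken as commercial.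

Step 1
Reactants: 1 tert-butyl 2-oxocyclohexane-1-carboxylate; 2 menthone (enantiomer as required for 13)
Product: 3 5'-methyl-2'-(propan-2-yl)-5,6,7,8-tetrahydrospiro[1,3-benzodioxine-2,1'-cyclohexan]-4-one (menthone spiro-dioxinone; O1 cis to isopropyl)
Conditions: TFAA, TFA, CH2Cl2, 0 °C → rt; separation of the two spiro diastereomers by chromatography/crystallisation
Reagents that add atoms: none
Why: Acid-mediated condensation of a β-keto tert-butyl ester with a ketone (1,3-dioxin-4-one synthesis, the tert-butyl group leaving as 2-methylpropene) is established for menthone-derived spiro-dioxinones; the spiro centre forms as two separable diastereomers, 3 being the one whose isopropyl group lies cis to the enol oxygen, and the two menthone centres are carried over unchanged.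

Step 2
Reactants: 3 menthone spiro-dioxinone
Product: 5 5',8-dimethyl-2'-(propan-2-yl)-5,6,7,8-tetrahydrospiro[1,3-benzodioxine-2,1'-cyclohexan]-4-one (both C8 epimers), via lithium dienolate 4 (not isolated)
Conditions: LiN(iPr)2, THF–DMPU, −78 °C; MeI, −78 → −40 °C
Reagents that add atoms: iodomethane, CI
Why: γ-Deprotonation of a 6-alkyl-1,3-dioxin-4-one and γ-alkylation of its lithium dienolate (vinylogous enolate alkylation) is known for this heterocycle; the new C8 centre (labdane C10) forms as a mixture, which is irrelevant because step 5 removes its hydrogen.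

Step 3
Reactants: 6 5,6-dihydro-2H-pyran-2-one
Product: 8 3-bromo-5,6-dihydro-2H-pyran-2-one, via dibromide 7 (not isolated)
Conditions: Br2, CH2Cl2, 0 °C; then Et3N, 0 °C → rt
Reagents that add atoms: bromine, BrBr
Why: Bromine addition to the enoate double bond followed by amine-induced dehydrobromination (addition–elimination) is the standard preparation of this α-bromo lactone; no stereocentre remains.

Step 4
Reactants: 8 3-bromo-5,6-dihydro-2H-pyran-2-one
Product: 9 3-ethenyl-5,6-dihydro-2H-pyran-2-one
Conditions: CH2=CHSnBu3, Pd(PPh3)4 (5 mol %), PhMe, 80 °C; used at once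
Reagents that add atoms: tributyl(ethenyl)stannane, C=C[Sn](CCCC)(CCCC)CCCC
Why: Stille cross-coupling of an α-bromo-α,β-unsaturated lactone with a vinylstannane is reliable and creates no stereocentre; the 2-acyl diene is used directly because such dienes dimerise by Diels–Alder reaction on standing.

Step 5
Reactants: 5 8-methyl menthone spiro-dioxinone; 9 3-ethenyl-5,6-dihydro-2H-pyran-2-one
Product: 13 (9R,10R)-13,14,15,16,18-pentanorlabda-4,7-dien-17,12-olid-19-oic acid (H-9 α; 10-methyl β; δ-lactone C17(=O)–O–C12 fused at C8–C9), via lithium dienolate 10 (not isolated), via lactone enolate 11 (not isolated), via dioxanone enolate 12 (not isolated)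
Conditions: LiN(iPr)2 (1.05 equiv), THF–DMPU, −78 °C; add 9, −78 → 0 °C, then rt; aq. HCl
Reagents that add atoms: none
Why: Proposed new method: γ-deprotonation of 5 gives the s-trans-locked lithium dienolate 10, whose terminal C10 adds to C9 of 9 (vinylogous Michael addition); the lactone dienolate 11 then closes ring B through its γ-carbon C6 onto C5, the β-carbon of the regenerated dioxinone (6-exo-trig Michael closure), and the dioxanone enolate 12 expels the acetal oxygen (E1cB) so that the hemiketal carboxylate collapses to the C4=C5 19-oate and menthone. The closest known reaction types are the anionic double Michael ([4+2]) annulation of lithium dienolates with acrylates, γ-selective reactions of dioxinone dienolates, conjugate addition to dioxinones and β-elimination of dioxanone enolates; the reasoning is that the two partners are ambident in a matched sense (C10 donor/C5 acceptor against C9 acceptor/C6 donor). C10 (quaternary) should be set by the menthone acetal, whose isopropyl-bearing carbon shields one face so that, with the appropriate enantiomer, C9 bonds on the α-face and the methyl ends β; C9 should be set relative to C10 in a compact synclinal transition state with the lactone ring over the C10-methyl flank and away from the acetal (the topicity that gives the cis-vicinal dialkyl pattern in annulations of 2-methylcyclohexanone enolates with β-substituted acceptors), so C11 ends cis to the methyl. The step needs γ- over α-attack of 10 (the α-carbon is a fully substituted ring-fusion carbon and the dienolate cannot serve as a diene) and C6→C5 closure instead of acylation at C19 by C8 (C8 is fully substituted, C6 is a free methylene terminus, and the fragmentation makes the closure irreversible). C5 is sp2 in 13, so the ring-fusion configuration is left open for step 8.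

Step 6
Reactants: 13 dienyl lactone acid
Product: 15 (8R,9S,10R)-13,14,15,16,18-pentanorlabd-4-en-17,12-olid-19-oic acid (trans-fused lactone; H-8 β), via cis-lactone 14 (not isolated)
Conditions: H2 (1 atm), Pd/C, EtOAc, rt; filter; DBU (3 equiv), PhMe, 80 °C
Reagents that add atoms: none
Why: Heterogeneous hydrogenation should reduce the trisubstituted C7=C8 bond and leave the tetrasubstituted carboxyl-conjugated C4=C5 bond, and base equilibration of the lactone α-carbon C8 should give the trans-fused lactone because the cis isomer holds C17 axial and syn to the C10 methyl (thermodynamic control of C8).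

Step 7
Reactants: 15 trans-lactone acid
Product: 16 (8R,9S,10R)-12,17-dihydroxy-13,14,15,16,18-pentanorlabd-4-en-19-oic acid
Conditions: LiOH (1 equiv), then LiBH4, THF, 0 °C → rt; aq. HCl
Reagents that add atoms: none
Why: LiBH4 reduces lactones to diols but not carboxylate salts or the conjugated tetrasubstituted alkene (chemoselective hydride reduction); no stereocentre is touched.

Step 8
Reactants: 16 diol enoic acid
Product: 18 (4S,5R,8R,9S,10R)-12,17-dihydroxy-13,14,15,16-tetranorlabdan-19-oic acid, via lithium enediolate 17 (not isolated)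
Conditions: Li, NH3 (l)/THF, −78 → −33 °C; MeI (1.5 equiv), −78 °C; NH4Cl
Reagents that add atoms: iodomethane, CI
Why: Dissolving-metal reduction of the α,β-unsaturated carboxylate with in situ C-alkylation (Birch-type reductive alkylation) should protonate C5 axially, anti to the C10 methyl (trans ring fusion, H-5 α), and methylate the exocyclic C4 enediolate from the α-face because the β-face is blocked by the syn-axial C10 methyl, leaving the carboxyl axial (β).

Step 9
Reactants: 18 diol acid
Product: 20 (4S,5R,8R,9S,10R,12E)-17-hydroxylabd-12-en-16,15-olid-19-oic acid, via hydroxy aldehyde 19 (not isolated)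
Conditions: TEMPO (cat.), PhI(OAc)2 (1.1 equiv), CH2Cl2, rt; then 3-(triphenylphosphoranylidene)oxolan-2-one (3 equiv), 40 °C
Reagents that add atoms: 3-(triphenylphosphoranylidene)oxolan-2-one, O=C1OCCC1=P(c1ccccc1)(c1ccccc1)c1ccccc1
Why: The oxoammonium oxidant should take the unbranched C12 alcohol in preference to the β-branched C17 alcohol, and the aldehyde is trapped in the same flask by the stabilised ylide (tandem oxidation–Wittig olefination) to give the (E)-alkylidene lactone; no stereocentre is formed.

Step 10
Reactants: 20 (E)-alkylidene lactone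
Product: 21 (4S,5R,8R,9S,10R)-17-hydroxylabd-13-en-16,15-olid-19-oic acid (target)
Conditions: RhCl3·3H2O (5 mol %), EtOH, 80 °C
Reagents that add atoms: none
Why: Rhodium hydride-mediated migration of the exocyclic double bond of an α-alkylidene-γ-butyrolactone into the ring (alkene isomerisation) should give the more stable endocyclic α-alkyl butenolide; all stereocentres are remote and untouched.

**Compound list**
1 | tert-butyl 2-oxocyclohexane-1-carboxylate | CC(C)(C)OC(=O)C1CCCCC1=O | starting material
2 | menthone, trans-5-methyl-2-(propan-2-yl)cyclohexan-1-one (configuration not encoded in the SMILES of 2 or its acetals) | CC(C)C1CCC(C)CC1=O | starting material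
3 | 5'-methyl-2'-(propan-2-yl)-5,6,7,8-tetrahydrospiro[1,3-benzodioxine-2,1'-cyclohexan]-4-one | CC(C)C1CCC(C)CC12OC3=C(CCCC3)C(=O)O2 | intermediate
4 | lithium dienolate of 3 (4-olate, C4=C4a and C8=C8a) | [Li+].CC(C)C1CCC(C)CC12OC3=CCCCC3=C([O-])O2 | intermediate
5 | 5',8-dimethyl-2'-(propan-2-yl)-5,6,7,8-tetrahydrospiro[1,3-benzodioxine-2,1'-cyclohexan]-4-one (8RS) | CC(C)C1CCC(C)CC12OC3=C(CCCC3C)C(=O)O2 | intermediate
6 | 5,6-dihydro-2H-pyran-2-one | O=C1OCCC=C1 | starting material
7 | 3,4-dibromooxan-2-one (racemic, from anti addition) | O=C1OCCC(Br)C1Br | intermediate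
8 | 3-bromo-5,6-dihydro-2H-pyran-2-one | O=C1OCCC=C1Br | intermediate
9 | 3-ethenyl-5,6-dihydro-2H-pyran-2-one | C=CC1=CCCOC1=O | intermediate
10 | lithium dienolate of 5 (C10 sp2, methyl-bearing) | [Li+].CC(C)C1CCC(C)CC12OC3=C(C)CCCC3=C([O-])O2 | intermediate
11 | lithium lactone dienolate, Michael adduct (C9–C10 formed; 10-methyl β, H-9 α) | [Li+].CC(C)C1CCC(C)CC12OC3=C(CCC[C@]3(C)[C@H]4CCOC([O-])=C4C=C)C(=O)O2 | intermediate
12 | lithium spiro-dioxanone enolate (ring B closed, C5 still bearing the acetal oxygen) | [Li+].CC(C)C1CCC(C)CC12O[C@]34CC=C5C(=O)OCC[C@@H]5[C@@]3(C)CCCC4=C([O-])O2 | intermediate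
13 | (9R,10R)-13,14,15,16,18-pentanorlabda-4,7-dien-17,12-olid-19-oic acid | C[C@]12CCCC(C(=O)O)=C1CC=C3C(=O)OCC[C@H]23 | intermediate
14 | (8S,9S,10R)-13,14,15,16,18-pentanorlabd-4-en-17,12-olid-19-oic acid (cis-fused lactone) | C[C@]12CCCC(C(=O)O)=C1CC[C@@H]3C(=O)OCC[C@H]23 | intermediate
15 | (8R,9S,10R)-13,14,15,16,18-pentanorlabd-4-en-17,12-olid-19-oic acid (trans-fused lactone) | C[C@]12CCCC(C(=O)O)=C1CC[C@H]3C(=O)OCC[C@H]23 | intermediate
16 | (8R,9S,10R)-12,17-dihydroxy-13,14,15,16,18-pentanorlabd-4-en-19-oic acid | C[C@]12CCCC(C(=O)O)=C1CC[C@@H](CO)[C@@H]2CCO | intermediate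
17 | tetralithium salt: C4 enediolate of the 19-carboxylate with both alkoxides (H-5 α) | [Li+].[Li+].[Li+].[Li+].C[C@]12CCCC(=C([O-])[O-])[C@@H]1CC[C@@H](C[O-])[C@@H]2CC[O-] | intermediate
18 | (4S,5R,8R,9S,10R)-12,17-dihydroxy-13,14,15,16-tetranorlabdan-19-oic acid | C[C@]12CCC[C@](C)(C(=O)O)[C@@H]1CC[C@@H](CO)[C@@H]2CCO | intermediate
19 | (4S,5R,8R,9S,10R)-17-hydroxy-12-oxo-13,14,15,16-tetranorlabdan-19-oic acid (in equilibrium with its lactol) | C[C@]12CCC[C@](C)(C(=O)O)[C@@H]1CC[C@@H](CO)[C@@H]2CC=O | intermediate
20 | (4S,5R,8R,9S,10R,12E)-17-hydroxylabd-12-en-16,15-olid-19-oic acid | C[C@]12CCC[C@](C)(C(=O)O)[C@@H]1CC[C@@H](CO)[C@@H]2C/C=C1\CCOC1=O | intermediate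
21 | (4S,5R,8R,9S,10R)-17-hydroxylabd-13-en-16,15-olid-19-oic acid | C[C@]12CCC[C@](C)(C(=O)O)[C@@H]1CC[C@@H](CO)[C@@H]2CCC1=CCOC1=O | target

**Step count and risks**
Total step count: 10. Longest linear sequence: 8 steps (1, 2, 5, 6, 7, 8, 9, 10).

Steps most likely to fail:

1. Step 5 (Proposed new method). The cascade may stop after the first conjugate addition, the lactone enolate may attack the dioxinone carbonyl instead of C5, or the acetal may discriminate the two faces of C10 only weakly. The fallback uses known reactions stepwise, from 5 and 9 back to 15. Compound 5 of the appropriate hand is converted with TBSOTf/Et3N into the tert-butyldimethylsilyl dienol ether F1. A γ-selective vinylogous Mukaiyama–Michael addition to 9 (BF3·OEt2, CH2Cl2, −78 °C) gives the dioxinone Michael adduct F2, whose C10 diastereomers can be separated because the menthone acetal is still in place. Thermolysis in toluene with tert-butanol (acylketene capture) gives the tert-butyl β-keto ester F3. NaH/PhNTf2 gives the enol triflate F4. Hydroboration of the vinyl group with 9-BBN and intramolecular B-alkyl Suzuki–Miyaura coupling (Pd(dppf)Cl2, Cs2CO3), followed by DBU equilibration at C8, gives the tert-butyl ester F5, and TFA then gives 15.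

2. Step 8. Electron transfer to the fully substituted acrylate salt may be incomplete, the C4 dianion may be protonated before it is methylated, or the lithium alkoxides may be O-methylated. The fallback runs from 16 back to 18. Silylation of both hydroxyl groups (TBSCl, imidazole; K2CO3/MeOH to cleave the silyl ester) gives the bis(tert-butyldimethylsilyl) ether acid F6. tert-Butyl 2,2,2-trichloroacetimidate gives the tert-butyl ester F7. The established reductive methylation of α,β-unsaturated esters (Li, NH3, THF; MeI) gives the methylated tert-butyl ester F8, and TFA/H2O removes the tert-butyl and silyl groups to give 18.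

3. Step 9. The intermediate lactol may be over-oxidised to the lactone before the ylide has reacted, and ylide may be lost to the carboxylic acid. The fallback runs from 18 back to 20 and makes the over-oxidation the route. Excess TEMPO/PhI(OAc)2 gives the δ-lactone F9 (oxidative lactonisation of the 1,5-diol at the less hindered carbinol), iBu2AlH at −78 °C gives the lactol F10, and the lactol is olefinated separately with the same ylide in toluene at 90 °C to give 20.

Further compounds
F1 | step 5 | tert-butyldimethylsilyl dienol ether of 5 | CC(C)C1CCC(C)CC12OC3=C(C)CCCC3=C(O[Si](C)(C)C(C)(C)C)O2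
F2 | step 5 | dioxinone Michael adduct with α-ethenyl lactone (10-methyl β, H-9 α; C8 epimers) | CC(C)C1CCC(C)CC12OC3=C(CCC[C@]3(C)[C@H]4CCOC(=O)C4C=C)C(=O)O2
F3 | step 5 | tert-butyl β-keto ester (C5 ketone, C10 quaternary; C4 and C8 epimers) | CC(C)(C)OC(=O)C1CCC[C@](C)([C@H]2CCOC(=O)C2C=C)C1=O
F4 | step 5 | enol triflate of F3 (C4=C5, triflate on C5; C8 epimers) | CC(C)(C)OC(=O)C1=C(OS(=O)(=O)C(F)(F)F)[C@@](C)([C@H]2CCOC(=O)C2C=C)CCC1
F5 | step 5 | tert-butyl ester of 15 | C[C@]12CCCC(C(=O)OC(C)(C)C)=C1CC[C@H]3C(=O)OCC[C@H]23
F6 | step 8 | 12,17-bis(tert-butyldimethylsilyl) ether of 16 | C[C@]12CCCC(C(=O)O)=C1CC[C@@H](CO[Si](C)(C)C(C)(C)C)[C@@H]2CCO[Si](C)(C)C(C)(C)C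
F7 | step 8 | tert-butyl ester of F6 | C[C@]12CCCC(C(=O)OC(C)(C)C)=C1CC[C@@H](CO[Si](C)(C)C(C)(C)C)[C@@H]2CCO[Si](C)(C)C(C)(C)C
F8 | step 8 | tert-butyl ester 12,17-bis(tert-butyldimethylsilyl) ether of 18 | C[C@]12CCC[C@](C)(C(=O)OC(C)(C)C)[C@@H]1CC[C@@H](CO[Si](C)(C)C(C)(C)C)[C@@H]2CCO[Si](C)(C)C(C)(C)C
F9 | step 9 | δ-lactone of 18 with C12 carbonyl and ring oxygen on C17 | C[C@]12CCC[C@](C)(C(=O)O)[C@@H]1CC[C@H]3COC(=O)C[C@H]23
F10 | step 9 | lactol from F9 (C12 hemiacetal, anomers) | C[C@]12CCC[C@](C)(C(=O)O)[C@@H]1CC[C@H]3COC(O)C[C@H]23
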